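## Retrosynthetic overview
1. Target 18 ⇐ acetylation of enol lactol 17. Lactol 17 ⇐ key C15–O(C12) oxa-Michael closure of the oxepane, followed by C3–O–C2 enol-lactolisation, starting from dialdehyde 15 and CH2O (which supplies C15).
2. 15 ⇐ ozonolysis of the C2=C3 bond of a sacrificial cyclopentene in triol 13.
3. 13 ⇐ methyl addition and ester reduction of tricyclic keto diester 11. Ketone 11 ⇐ cyclopentene annulation of enone 8 (conjugate propargylation, then gold 5-endo-dig closure).
4. 8 ⇐ enantioselective desymmetrising dehydrogenation of meso ketone 6. Ketone 6 ⇐ Rh cyclopropanation of cyclohept-4-enone 4, and 4 ⇐ RCM of dienone 3.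
5. Ring order: cycloheptene, then cyclopropane, then cyclopentene (later cleaved), then oxepane and dihydropyran together in the last step.

Numbering (aromadendrane):
- C1 and C5 are the ring-fusion CH carbons.
- C2 is the acetal CH and C3 the enol-ether CH.
- C4 is the enol-ether carbon that bears C15H2.
- C6 and C7 are the cyclopropane CH carbons; C8 and C9 are CH2.
- C10 is the carbinol carbon and C14 its methyl.
- C11 is the quaternary cyclopropane carbon, with C12 the endo CH2O and C13 the exo CH2O.

Assumption: the (R,R)-lithium amide is taken to remove the α-proton that leads to (1R,7S)-8. If the sense proves opposite, the (S,S)-amide is used and nothing else changes.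

## Route

Step 1
Reactants: 1 4-pentenoyl chloride; 2 3-butenylmagnesium bromide
Product: 3 nona-1,8-dien-5-one
Conditions: Fe(acac)3 (3 mol %), THF, −78 °C
Reagents that add atoms: none
Why: Iron-catalysed acylation of a Grignard reagent with an acid chloride stops at the ketone, and no stereocentre is formed.

Step 2
Reactants: 3 nona-1,8-dien-5-one
Product: 4 cyclohept-4-en-1-one
Conditions: second-generation Grubbs catalyst (1 mol %), CH2Cl2 (0.02 M), 40 °C
Reagents that add atoms: none
Why: Ring-closing metathesis of two terminal alkenes to an unstrained seven-membered ring is driven by loss of ethene.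

Step 3
Reactants: 4 cyclohept-4-en-1-one; 5 dimethyl diazomalonate
Product: 6 dimethyl (1R,7S)-4-oxobicyclo[5.1.0]octane-8,8-dicarboxylate (meso)
Conditions: Rh2(esp)2 (0.5 mol %), CH2Cl2, 0 °C to rt, slow addition of 5 (1.5 equiv)
Reagents that add atoms: none
Why: Rhodium-carbenoid cyclopropanation is a concerted syn addition, so C6 and C7 are set cis and the product is the meso ketone.

Step 4
Reactants: 6 meso keto diester
Product: 8 dimethyl (1R,7S)-4-oxobicyclo[5.1.0]oct-2-ene-8,8-dicarboxylate, via lithium enolate 7 (not isolated)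
Conditions: (R,R)-bis(1-phenylethyl)amine·HCl, n-BuLi (2 equiv), THF, −78 °C; add 6; then PhS(Cl)=NtBu, −78 °C
Reagents that add atoms: none
Why: Enantioselective deprotonation of a meso ketone by a LiCl-modified C2-symmetric chiral lithium amide, followed by Mukaiyama dehydrogenation of the enolate, selects one of the two enantiotopic α-CH2 groups and so fixes the absolute configuration at C6 and C7.

Step 5
Reactants: 8 enone; 9 allenyltributylstannane
Product: 10 dimethyl (1R,2R,7S)-4-(tert-butyldimethylsilyloxy)-2-(prop-2-yn-1-yl)bicyclo[5.1.0]oct-3-ene-8,8-dicarboxylate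
Conditions: TBSOTf (1.2 equiv), CH2Cl2, −78 °C
Reagents that add atoms: tert-butyldimethylsilyl triflate CC(C)(C)[Si](C)(C)OS(=O)(=O)C(F)(F)F
Why: In this silyl-triflate-mediated conjugate propargylation (SE2′ of the allenylstannane), attack occurs anti to the cyclopropane because the endo ester blocks the other face; this sets C5, and the enolate is trapped regiospecifically as the C1=C10 silyl enol ether.

Step 6
Reactants: 10 propargylated silyl enol ether
Product: 11 dimethyl (1R,5R,6R,7S)-10-oxo-14,15-dinoraromadendr-2-ene-12,13-dioate (cis-fused, H-1 and H-5 on the face of C11)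
Conditions: Ph3PAuCl (5 mol %), AgBF4 (5 mol %), CH2Cl2/MeOH 10:1, 40 °C
Reagents that add atoms: none
Why: Cationic monovalent gold triggers a 5-endo-dig carbocyclisation of the silyl enol ether onto the terminal alkyne (Conia-ene type), and the short tether allows only cis fusion, which sets C1 and places the alkene at C2=C3.

Step 7
Reactants: 11 tricyclic keto diester
Product: 12 dimethyl (1R,5R,6R,7S,10S)-10-hydroxy-15-noraromadendr-2-ene-12,13-dioate
Conditions: MeLi, CeCl3 (anhydrous), THF, −78 °C; aq. NH4Cl
Reagents that add atoms: methyllithium [Li]C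
Why: The weakly basic organocerium reagent undergoes 1,2-addition without enolising the β,γ-unsaturated ketone or touching the hindered esters, and it attacks the convex face anti to the C1–C2 bond, which places C14 syn to H-1 (10S).

Step 8
Reactants: 12 hydroxy diester
Product: 13 (1R,5R,6R,7S,10S)-15-noraromadendr-2-ene-10,12,13-triol
Conditions: LiAlH4, THF, 0 °C to rt; H2O, aq. NaOH
Reagents that add atoms: none
Why: Hydride reduction converts both cyclopropane esters to the 1,1-bis(hydroxymethyl) unit, and neither the alkene nor any stereocentre is affected.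

Step 9
Reactants: 13 triol
Product: 15 (1R,5R,6R,7S,10S)-10,12,13-trihydroxy-15-nor-2,3-secoaromadendrane-2,3-dial (used crude; it rests as lactols), via secondary ozonide 14 (not isolated)
Conditions: O3, CH2Cl2, −78 °C; then Me2S, −78 °C to rt
Reagents that add atoms: ozone [O-][O+]=O
Why: Reductive ozonolysis cleaves the only alkene and delivers both aldehydes without any oxidant that would attack the three free hydroxyl groups, and C1 and C5 stay cis.

Step 10
Reactants: 15 trihydroxy dialdehyde
Product: 18 target CNP0250836.3, via alpha-methylene aldehyde 16 (not isolated), via enol lactol 17 (not isolated)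
Conditions: aq. CH2O (37 %, 1.1 equiv), pyrrolidine (20 mol %), 4-Me2NC6H4CO2H (20 mol %), CH2Cl2, 35 °C; then pyridine, Ac2O (10 equiv), DMAP (5 mol %), 0 °C
Reagents that add atoms: formaldehyde C=O; acetic anhydride CC(=O)OC(C)=O
Why: Proposed new method: this is an interrupted organocatalytic α-methylenation in which pyrrolidine condenses only with the unhindered C3 aldehyde (the C2 aldehyde is flanked by C10 and C5 and rests as a lactol), the enamine adds to CH2O and loses water to give the α-methylene iminium ion and enal 16, the terminal CH2 (C15) is then attacked 7-endo-trig by the endo C12–OH that the cis-cyclopropane holds next to C5 (the exo C13–OH cannot reach, which makes C11 stereogenic, while addition of the tertiary C10–OH is reversible and could only lead to a bridgehead enol ether, so it is a dead end), the resulting α-branched C3 aldehyde enolises and its enol oxygen closes on the C2 aldehyde as iridodial closes to nepetalactol, giving 17, and acetylation finally freezes the lactol as the axial (anomeric) acetate trans to the C1–C10 bond and esterifies C13–OH while leaving the tertiary alcohol free; the closest known reaction types are amine/acid-catalysed α-methylenation of aldehydes with formaldehyde, intramolecular oxa-Michael addition to enals, and the Michael/enol-lactolisation/acetylation sequence of iridoid synthesis, but their merger, and oxepane closure onto a 2-substituted acrolein made in situ, has not been shown.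

## Compound list
1 | 4-pentenoyl chloride | C=CCCC(=O)Cl | starting material
2 | 3-butenylmagnesium bromide | C=CCC[Mg]Br | starting material
3 | nona-1,8-dien-5-one | C=CCCC(=O)CCC=C | intermediate
4 | cyclohept-4-en-1-one | O=C1CCC=CCC1 | intermediate
5 | dimethyl diazomalonate | COC(=O)C(=[N+]=[N-])C(=O)OC | starting material
6 | dimethyl (1R,7S)-4-oxobicyclo[5.1.0]octane-8,8-dicarboxylate (meso) | COC(=O)C1(C(=O)OC)[C@@H]2CCC(=O)CC[C@H]12 | intermediate
7 | lithium (1R,7S)-8,8-bis(methoxycarbonyl)bicyclo[5.1.0]oct-3-en-4-olate | [Li+].COC(=O)C1(C(=O)OC)[C@@H]2CC=C([O-])CC[C@H]12 | intermediate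
8 | dimethyl (1R,7S)-4-oxobicyclo[5.1.0]oct-2-ene-8,8-dicarboxylate | COC(=O)C1(C(=O)OC)[C@@H]2C=CC(=O)CC[C@H]12 | intermediate
9 | allenyltributylstannane | C=C=C[Sn](CCCC)(CCCC)CCCC | starting material
10 | dimethyl (1R,2R,7S)-4-(tert-butyldimethylsilyloxy)-2-(prop-2-yn-1-yl)bicyclo[5.1.0]oct-3-ene-8,8-dicarboxylate | COC(=O)C1(C(=O)OC)[C@@H]2[C@@H](CC#C)C=C(O[Si](C)(C)C(C)(C)C)CC[C@H]12 | intermediate
11 | dimethyl (1R,5R,6R,7S)-10-oxo-14,15-dinoraromadendr-2-ene-12,13-dioate | COC(=O)C1(C(=O)OC)[C@@H]2[C@H]3CC=C[C@H]3C(=O)CC[C@H]12 | intermediate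
12 | dimethyl (1R,5R,6R,7S,10S)-10-hydroxy-15-noraromadendr-2-ene-12,13-dioate | COC(=O)C1(C(=O)OC)[C@@H]2[C@H]3CC=C[C@H]3[C@@](C)(O)CC[C@H]12 | intermediate
13 | (1R,5R,6R,7S,10S)-15-noraromadendr-2-ene-10,12,13-triol | OCC1(CO)[C@@H]2[C@H]3CC=C[C@H]3[C@@](C)(O)CC[C@H]12 | intermediate
14 | secondary ozonide (C2/C3 1,2,4-trioxolane) of 13, ozonide carbons undefined | OCC1(CO)[C@@H]2[C@H]3CC4OOC(O4)[C@H]3[C@@](C)(O)CC[C@H]12 | intermediate
15 | (1R,5R,6R,7S,10S)-10,12,13-trihydroxy-15-nor-2,3-secoaromadendrane-2,3-dial | OCC1(CO)[C@@H]2[C@@H](CC=O)[C@@H](C=O)[C@@](C)(O)CC[C@H]12 | intermediate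
16 | (1R,5R,6S,7S,10S)-10,12,13-trihydroxy-2,3-secoaromadendr-4(15)-ene-2,3-dial | OCC1(CO)[C@@H]2[C@@H](C(=C)C=O)[C@@H](C=O)[C@@](C)(O)CC[C@H]12 | intermediate
17 | (1R,2S,5R,6S,7S,10S,11S)-2,3:12,15-diepoxy-2,3-secoaromadendr-3-ene-2,10,13-triol (enol lactol) | OC[C@@]12COCC3=CO[C@H](O)[C@@H]4[C@H]3[C@@H]1[C@@H]2CC[C@]4(C)O | intermediate
18 | (1R,2R,5R,6S,7S,10S,11R)-2,13-diacetoxy-2,3:12,15-diepoxy-2,3-secoaromadendr-3-en-10-ol (CNP0250836.3) | CC(=O)OC[C@@]12COCC3=CO[C@H](OC(C)=O)[C@@H]4[C@H]3[C@@H]1[C@@H]2CC[C@]4(C)O | target

## Step count and risks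
Total steps: 10. Longest linear sequence: 10 (from 1 and 2 to 18).

**Step 10 (the new cascade).** It may fail in three ways. The β-hydroxy aldehyde may undergo retro-aldol cleavage or dehydration under amine catalysis. The tertiary hydroxyl may interfere. The seven-membered closure may be too slow.

The fallback sets out from 12 and comes back at 18. It uses a protected, stepwise sequence of known reactions.
- TESOTf and 2,6-lutidine give the C10 triethylsilyl ether diester F4.
- LiAlH4 gives the silyl ether diol F5.
- O3 then Me2S gives the silyl ether dialdehyde F6.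
- Stoichiometric dimethylmethyleneammonium iodide with Et3N in CH2Cl2 gives the isolated silyl ether α-methylene aldehyde F7.
- Catalytic DBU in toluene effects the base-mediated oxa-Michael closure and lactolisation to the silyl ether enol lactol F8.
- Ac2O, pyridine and DMAP give the silyl ether diacetate F9.
- HF·pyridine buffered with pyridine releases 18.

**Step 4.** The flexible cycloheptanone may give only moderate enantiomeric excess.

The fallback sets out from 5 and comes back at 8. It moves the enantio-determining event into the cyclopropanation.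
- Compound 5 and excess commercial cyclohepta-1,3-diene react with Cu(MeCN)4PF6 and a chiral bis(oxazoline) carrying two benzylic side arms on the bridge carbon (toluene, 50 °C). This gives dimethyl (1R,7S)-bicyclo[5.1.0]oct-2-ene-8,8-dicarboxylate F1.
- Closed-shell allylic oxidation with SeO2 and t-BuOOH gives the C10 allylic alcohol F2. Radical oxidants are avoided because of the cyclopropylcarbinyl position.
- Dess–Martin periodinane gives 8.

**Step 7.** The doubly activated C1–H may be enolised, the alkene may move into conjugation, or the facial selectivity may be poor.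

The fallback sets out from 11 and comes back at 13. Corey–Chaykovsky methylene transfer with dimethylsulfonium methylide gives the C10 spiro-epoxide diester F3. If the other face is needed, the reversibly adding dimethylsulfoxonium methylide is used instead. LiAlH4 then opens the epoxide at its CH2 to create C14 and reduces both esters in the same operation, which gives 13.

## Further compounds
F1 | step 4 | dimethyl (1R,7S)-bicyclo[5.1.0]oct-2-ene-8,8-dicarboxylate | COC(=O)C1(C(=O)OC)[C@@H]2C=CCCC[C@H]12
F2 | step 4 | dimethyl (1R,7S)-4-hydroxybicyclo[5.1.0]oct-2-ene-8,8-dicarboxylate (C4 epimers) | COC(=O)C1(C(=O)OC)[C@@H]2C=CC(O)CC[C@H]12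
F3 | step 7 | C10 spiro-epoxide of 11 (CH2 syn to H-1) | COC(=O)C1(C(=O)OC)[C@@H]2[C@H]3CC=C[C@H]3[C@]4(CO4)CC[C@H]12
F4 | step 10 | C10 triethylsilyl ether of 12 | COC(=O)C1(C(=O)OC)[C@@H]2[C@H]3CC=C[C@H]3[C@@](C)(O[Si](CC)(CC)CC)CC[C@H]12
F5 | step 10 | C10 triethylsilyl ether of 13 | OCC1(CO)[C@@H]2[C@H]3CC=C[C@H]3[C@@](C)(O[Si](CC)(CC)CC)CC[C@H]12
F6 | step 10 | C10 triethylsilyl ether of 15 | OCC1(CO)[C@@H]2[C@@H](CC=O)[C@@H](C=O)[C@@](C)(O[Si](CC)(CC)CC)CC[C@H]12
F7 | step 10 | C10 triethylsilyl ether of 16 | OCC1(CO)[C@@H]2[C@@H](C(=C)C=O)[C@@H](C=O)[C@@](C)(O[Si](CC)(CC)CC)CC[C@H]12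
F8 | step 10 | C10 triethylsilyl ether of 17 | OC[C@@]12COCC3=CO[C@H](O)[C@@H]4[C@H]3[C@@H]1[C@@H]2CC[C@]4(C)O[Si](CC)(CC)CC
F9 | step 10 | C10 triethylsilyl ether of 18 | CC(=O)OC[C@@]12COCC3=CO[C@H](OC(C)=O)[C@@H]4[C@H]3[C@@H]1[C@@H]2CC[C@]4(C)O[Si](CC)(CC)CC
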